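**Plan**

- Locants follow the furo[3,2-b]furan-2-one skeleton (C-2 carbonyl, C-3, C-3a = OCH, O-4, C-5, C-6, C-6a = C(CH3)O; C-1′ is the first chain carbon). The ring-fusion bond C-3a–C-6a joins a methyl carbinol carbon to an oxygen-bearing CH that is β to the lactone carbonyl. It is therefore read as a ketyl (from a methyl ketone) adding to the β-carbon of a β-alkoxyacrylate, which closes the oxolane ring.
- Retrosynthetic cuts: C-1′–C-2′ (Wittig); O-1–C-2 together with inversion of C-3a (retro-oxa-Michael/oxa-Michael, lactonisation); C-3a–C-6a (key ring closure); O-4–C-3a and a temporary ester bond C-2–O–C-1′ (a seven-membered ring that is not in the target); C-6–C-6a (epoxide opening).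
- Forward: (S)-2-methylglycidol, then the diol, then the temporary 1,4-dioxepin-5-one ring, then the methyl ketone, then the oxolane ring by the key step (bridged bicycle). The temporary ring is then opened, the chain is joined, the γ-lactone ring is closed last, and hydrogenation finishes.
- Stereochemistry: C-5 comes from the glycidol. In the key step the temporary lactone bridge forces C-3 cis to C-1′ and leaves the exo position for the samarium-bound oxygen, which sets C-6a (OH cis to the C-5 methyl). C-3a is formed epimeric on purpose and is inverted in a stereoconvergent base step in which only the cis isomer can lactonise.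

Key step: step 5

Remark: (S)-2-methylglycidol is taken as a commercial, enantiomerically pure starting material, so the configuration of C-5 is bought in and never touched.

**Route**

Step 1
Reactants: 1 (S)-2-methylglycidol
Product: 2 (2R)-2-methylpent-4-ene-1,2-diol
Conditions: CH2=CHMgBr (2.5 equiv), CuI (10 mol %), THF, −30 to 0 °C; aq NH4Cl
Reagents that add atoms: vinylmagnesium bromide, C=C[Mg]Br
Why: Copper-catalysed Grignard opening of the 2,2-disubstituted epoxide by SN2 attack at its unsubstituted CH2 should give the homoallylic 1,2-diol, and since no bond to the quaternary carbinol carbon is touched the configuration of 1 is carried into C-5 unchanged.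

Step 2
Reactants: 2 (2R)-2-methylpent-4-ene-1,2-diol
Product: 3 (2R)-2-hydroxy-2-methylpent-4-en-1-yl prop-2-ynoate
Conditions: HC≡CCO2H, DCC, DMAP (5 mol %), CH2Cl2, −20 °C
Reagents that add atoms: propiolic acid, C#CC(=O)O
Why: Steglich esterification should acylate the primary hydroxyl selectively, because the tertiary hydroxyl is too hindered to react with the O-acylisourea at low temperature; no stereocenter is involved.

Step 3
Reactants: 3 (2R)-2-hydroxy-2-methylpent-4-en-1-yl prop-2-ynoate
Product: 4 (2R)-2-methyl-2-(prop-2-en-1-yl)-2,3-dihydro-5H-1,4-dioxepin-5-one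
Conditions: PMe3 (10 mol %), CH2Cl2 (0.01 M), 0 °C to rt
Reagents that add atoms: none
Why: In this phosphine-catalysed intramolecular oxa-Michael addition PMe3 adds to the ynoate to give a β-phosphonium enolate that deprotonates the tertiary alcohol, and the alkoxide then displaces the phosphine at the β-carbon by addition–elimination, which under high dilution should close the seven-membered cyclic β-alkoxyacrylate (necessarily Z in a ring of this size) without touching the stereocenter.

Step 4
Reactants: 4 (2R)-2-methyl-2-(prop-2-en-1-yl)-2,3-dihydro-5H-1,4-dioxepin-5-one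
Product: 5 (2R)-2-methyl-2-(2-oxopropyl)-2,3-dihydro-5H-1,4-dioxepin-5-one
Conditions: PdCl2 (10 mol %), CuCl (1 equiv), O2 (1 atm), DMF/H2O (7:1), rt
Reagents that add atoms: water, O
Why: Tsuji–Wacker oxidation should convert the terminal alkene into the methyl ketone with Markovnikov regiochemistry, while the electron-poor push–pull enol ether of the ring is not attacked by divalent palladium; no stereocenter is formed.

Step 5
Reactants: 5 (2R)-2-methyl-2-(2-oxopropyl)-2,3-dihydro-5H-1,4-dioxepin-5-one
Product: 7 (1R,6R,7S)-7-hydroxy-1,7-dimethyl-3,9-dioxabicyclo[4.2.1]nonan-4-one, via samarium alkoxide enolate 6 (not isolated)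
Conditions: SmI2 (2.5 equiv), MeOH (3 equiv), THF, 0 °C
Reagents that add atoms: none
Why: SmI2 transfers one electron to the methyl ketone and the ketyl carbon (C-6a) adds to the β-carbon (C-3a) of the cyclic β-alkoxyacrylate; a second electron turns the α-ester radical into the trivalent samarium enolate 6, which methanol protonates before it can expel the β-oxygen. The closest known reaction type is the SmI2-mediated reductive ketyl–olefin cyclisation of ketones tethered to β-alkoxyacrylates, here run on a cyclic acrylate. The oxolane ring closes in the 5-exo-trig mode and, because O-4, C-5 and C-3a already lie in the seven-membered ring, the product is the bridged 3,9-dioxabicyclo[4.2.1]nonane. C-3a is set by the temporary lactone ring: the acetonyl arm on C-5 can reach only the alkene face on its own side, so C-3 and C-1′ must end cis on the new oxolane. C-6a is set by the preference of the bulky, electron-rich samarium-bound oxygen for the exo position, anti to the enoate (the usual sense of 5-exo ketyl–enoate closures) and away from the four-atom lactone bridge, which puts the new hydroxyl cis to the C-5 methyl group as the target requires. The step needs chemoselective ketyl formation and exo orientation of the oxygen; the first is secured by the push–pull alkene, which SmI2 does not reduce directly, and the second by the bridge, which crowds the endo position.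

Step 6
Reactants: 7 (1R,6R,7S)-7-hydroxy-1,7-dimethyl-3,9-dioxabicyclo[4.2.1]nonan-4-one
Product: 8 methyl 2-[(2R,3S,5R)-3-hydroxy-5-(hydroxymethyl)-3,5-dimethyloxolan-2-yl]acetate
Conditions: K2CO3 (0.2 equiv), MeOH, 0 °C
Reagents that add atoms: methanol, CO
Why: Base-catalysed transesterification of the strained bridged seven-membered lactone should release the methyl ester and the primary alcohol under conditions too mild for enolisation, so the three stereocenters are unchanged and the primary hydroxyl is freed before any strong base is used, where it could compete as a Michael donor.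

Step 7
Reactants: 8 methyl 2-[(2R,3S,5R)-3-hydroxy-5-(hydroxymethyl)-3,5-dimethyloxolan-2-yl]acetate
Product: 9 methyl 2-[(2R,3S,5R)-5-formyl-3-hydroxy-3,5-dimethyloxolan-2-yl]acetate
Conditions: Dess–Martin periodinane, CH2Cl2, 0 °C to rt
Reagents that add atoms: none
Why: Dess–Martin oxidation should convert the primary alcohol into the aldehyde without touching the tertiary alcohol, and the aldehyde cannot epimerise because its α-carbon is quaternary.

Step 8
Reactants: 10 11-bromoundec-1-ene; 11 1-(benzyloxy)-4-iodobenzene
Product: 13 1-(benzyloxy)-4-(11-bromoundecyl)benzene, via alkyl borane 12 (not isolated)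
Conditions: 9-BBN, THF, 0 °C to rt; then 11, PdCl2(dppf) (3 mol %), K3PO4, DMF/H2O, rt to 40 °C
Reagents that add atoms: none
Why: Anti-Markovnikov hydroboration of the terminal alkene followed by B-alkyl Suzuki–Miyaura coupling should join the chain to the arene, because oxidative addition of zerovalent palladium to the aryl iodide is far faster than to the primary alkyl bromide, which is kept for the next step.

Step 9
Reactants: 13 1-(benzyloxy)-4-(11-bromoundecyl)benzene
Product: 14 {11-[4-(benzyloxy)phenyl]undecyl}triphenylphosphonium bromide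
Conditions: PPh3, MeCN, reflux
Reagents that add atoms: triphenylphosphine, c1ccc(cc1)P(c1ccccc1)c1ccccc1
Why: SN2 quaternisation of triphenylphosphine by the primary bromide should give the Wittig salt.

Step 10
Reactants: 14 {11-[4-(benzyloxy)phenyl]undecyl}triphenylphosphonium bromide; 9 methyl 2-[(2R,3S,5R)-5-formyl-3-hydroxy-3,5-dimethyloxolan-2-yl]acetate
Product: 16 methyl 2-[(2R,3S,5R)-5-{(1Z)-12-[4-(benzyloxy)phenyl]dodec-1-en-1-yl}-3-hydroxy-3,5-dimethyloxolan-2-yl]acetate, via phosphonium ylide 15 (not isolated)
Conditions: 14 (1.3 equiv), NaN(SiMe3)2, THF, −78 to 0 °C; then 9, −78 °C to rt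
Reagents that add atoms: none
Why: Wittig olefination with the non-stabilised ylide at low temperature should join C-1′ to C-2′ as the Z-alkene (its geometry is irrelevant, since it is hydrogenated later) without touching the ester, the tertiary alcohol or any stereocenter.

Step 11
Reactants: 16 methyl 2-[(2R,3S,5R)-5-{(1Z)-12-[4-(benzyloxy)phenyl]dodec-1-en-1-yl}-3-hydroxy-3,5-dimethyloxolan-2-yl]acetate
Product: 19 (3aS,5R,6aS)-5-{(1Z)-12-[4-(benzyloxy)phenyl]dodec-1-en-1-yl}-5,6a-dimethyltetrahydrofuro[3,2-b]furan-2(3H)-one, via ring-opened enoate 17 (not isolated), via cis-hydroxy ester 18 (not isolated)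
Conditions: KOt-Bu (0.3 equiv), THF, 0 °C to rt
Reagents that add atoms: none
Why: In this base-mediated retro-oxa-Michael/oxa-Michael equilibration with lactonisation the ester enolate expels the C-5 alkoxide to give enoate 17, re-addition to either face of the enoate is reversible, and only the 2,3-cis isomer 18 can lactonise, so the material should be drained into the cis-fused lactone in which C-3a is dictated by the fixed configuration of C-6a.

Step 12
Reactants: 19 (3aS,5R,6aS)-5-{(1Z)-12-[4-(benzyloxy)phenyl]dodec-1-en-1-yl}-5,6a-dimethyltetrahydrofuro[3,2-b]furan-2(3H)-one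
Product: 20 plakortone N
Conditions: H2 (1 atm), Pd/C (10%), EtOAc, rt
Reagents that add atoms: none
Why: Heterogeneous hydrogenation in a non-acidic solvent should saturate the disubstituted alkene and cleave the benzyl ether in one operation, leaving the lactone, the allylic C–O bond and the three stereocenters untouched.

**Compound list**

1 | (S)-2-methylglycidol, [(2S)-2-methyloxiran-2-yl]methanol | C[C@]1(CO)CO1 | starting material
2 | (2R)-2-methylpent-4-ene-1,2-diol | C[C@](O)(CO)CC=C | intermediate
3 | (2R)-2-hydroxy-2-methylpent-4-en-1-yl prop-2-ynoate | C[C@](O)(COC(=O)C#C)CC=C | intermediate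
4 | (2R)-2-methyl-2-(prop-2-en-1-yl)-2,3-dihydro-5H-1,4-dioxepin-5-one | C[C@]1(COC(=O)/C=C\O1)CC=C | intermediate
5 | (2R)-2-methyl-2-(2-oxopropyl)-2,3-dihydro-5H-1,4-dioxepin-5-one | C[C@]1(COC(=O)/C=C\O1)CC(C)=O | intermediate
6 | bis(diiodosamarium) C-7 alkoxide and lactone enolate of 7 | C[C@@]12COC(O[Sm](I)I)=C[C@@H](O1)[C@@](C)(O[Sm](I)I)C2 | intermediate (not isolated)
7 | (1R,6R,7S)-7-hydroxy-1,7-dimethyl-3,9-dioxabicyclo[4.2.1]nonan-4-one | C[C@@]12COC(=O)C[C@@H](O1)[C@@](C)(O)C2 | intermediate
8 | methyl 2-[(2R,3S,5R)-3-hydroxy-5-(hydroxymethyl)-3,5-dimethyloxolan-2-yl]acetate | C[C@]1(CO)C[C@](C)(O)[C@@H](CC(=O)OC)O1 | intermediate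
9 | methyl 2-[(2R,3S,5R)-5-formyl-3-hydroxy-3,5-dimethyloxolan-2-yl]acetate | C[C@]1(C=O)C[C@](C)(O)[C@@H](CC(=O)OC)O1 | intermediate
10 | 11-bromoundec-1-ene | C=CCCCCCCCCCBr | starting material
11 | 1-(benzyloxy)-4-iodobenzene | Ic1ccc(OCc2ccccc2)cc1 | starting material
12 | 9-(11-bromoundecyl)-9-borabicyclo[3.3.1]nonane | BrCCCCCCCCCCCB1C2CCCC1CCC2 | intermediate (not isolated)
13 | 1-(benzyloxy)-4-(11-bromoundecyl)benzene | BrCCCCCCCCCCCc1ccc(OCc2ccccc2)cc1 | intermediate
14 | {11-[4-(benzyloxy)phenyl]undecyl}triphenylphosphonium bromide | [Br-].c1ccc(cc1)[P+](CCCCCCCCCCCc1ccc(OCc2ccccc2)cc1)(c1ccccc1)c1ccccc1 | intermediate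
15 | {11-[4-(benzyloxy)phenyl]undecylidene}triphenylphosphorane | c1ccc(cc1)P(=CCCCCCCCCCCc1ccc(OCc2ccccc2)cc1)(c1ccccc1)c1ccccc1 | intermediate (not isolated)
16 | methyl 2-[(2R,3S,5R)-5-{(1Z)-12-[4-(benzyloxy)phenyl]dodec-1-en-1-yl}-3-hydroxy-3,5-dimethyloxolan-2-yl]acetate | C[C@]1(/C=C\CCCCCCCCCCc2ccc(OCc3ccccc3)cc2)C[C@](C)(O)[C@@H](CC(=O)OC)O1 | intermediate
17 | methyl (2E,4S,6R,7Z)-18-[4-(benzyloxy)phenyl]-4,6-dihydroxy-4,6-dimethyloctadeca-2,7-dienoate | COC(=O)/C=C/[C@@](C)(O)C[C@@](C)(O)/C=C\CCCCCCCCCCc1ccc(OCc2ccccc2)cc1 | intermediate (not isolated)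
18 | methyl 2-[(2S,3S,5R)-5-{(1Z)-12-[4-(benzyloxy)phenyl]dodec-1-en-1-yl}-3-hydroxy-3,5-dimethyloxolan-2-yl]acetate | C[C@]1(/C=C\CCCCCCCCCCc2ccc(OCc3ccccc3)cc2)C[C@](C)(O)[C@H](CC(=O)OC)O1 | intermediate (not isolated)
19 | (3aS,5R,6aS)-5-{(1Z)-12-[4-(benzyloxy)phenyl]dodec-1-en-1-yl}-5,6a-dimethyltetrahydrofuro[3,2-b]furan-2(3H)-one | C[C@]1(/C=C\CCCCCCCCCCc2ccc(OCc3ccccc3)cc2)C[C@]2(C)OC(=O)C[C@@H]2O1 | intermediate
20 | plakortone N, (3aS,5S,6aS)-5-[12-(4-hydroxyphenyl)dodecyl]-5,6a-dimethyltetrahydrofuro[3,2-b]furan-2(3H)-one | C[C@]1(CCCCCCCCCCCCc2ccc(O)cc2)C[C@]2(C)OC(=O)C[C@@H]2O1 | target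

**Step count and risks**

Total steps: 12. Longest linear sequence: 10 (steps 1–7 and 10–12); steps 8 and 9 make the side-chain fragment.

Steps most likely to fail:

1. Step 5. The ketyl oxygen may take the endo orientation, or the samarium enolate may expel the β-oxygen before it is protonated; either would erode the configuration at C-6a or lead to ring-opened, over-reduced material. The fallback gives up both the temporary ring and ring closure through C-3a–C-6a, and sets out from diol 2. Silylation of the primary hydroxyl (TBSCl, imidazole) should give silyl ether F1, and Tsuji–Wacker oxidation hydroxy ketone F2. Addition of lithiated ethyl propiolate (LiC≡CCO2Et, THF, −78 °C) should give ynoate diol F3 as both C-4 epimers. Semihydrogenation (H2, Pd/CaCO3 poisoned with Pb(OAc)2, quinoline) with spontaneous lactonisation should give butenolide F4. DBU-promoted oxa-Michael closure should then give bicyclic lactone F5 beside its diastereomer F6, which is removed by chromatography. Bu4NF should give alcohol F7, Dess–Martin oxidation aldehyde F8, and Wittig reaction with ylide 15 comes back to the route at 19.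

2. Step 3. Intermolecular oxa-Michael oligomerisation may outrun closure of the seven-membered ring by the hindered tertiary alkoxide. The fallback builds the same ring by acetal chemistry instead of conjugate addition, and sets out from diol 2. Steglich esterification of the primary hydroxyl with 3,3-dimethoxypropanoic acid should give acetal ester F9. Heating with PPTS in toluene with removal of methanol should close the ring by transacetalisation with the tertiary hydroxyl and β-elimination of methanol, coming back to the route at 4.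

3. Step 11. Expulsion of the tertiary alkoxide from the ester enolate may be slow, so that intermolecular Claisen-type condensation competes with the equilibration. The fallback changes the oxidation level and sets out from ester 16. Reduction with i-Bu2AlH at −78 °C should give aldehyde F10, whose retro-oxa-Michael/oxa-Michael equilibration (catalytic DBU) is far easier than that of the ester. The cis isomer is drained as bicyclic lactol F11, and oxidation of the lactol (TEMPO, PhI(OAc)2) comes back to the route at 19.

**Further compounds**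

F1 | step 5 | (2R)-1-{[tert-butyl(dimethyl)silyl]oxy}-2-methylpent-4-en-2-ol | C[C@](O)(CO[Si](C)(C)C(C)(C)C)CC=C
F2 | step 5 | (4R)-5-{[tert-butyl(dimethyl)silyl]oxy}-4-hydroxy-4-methylpentan-2-one | C[C@](O)(CO[Si](C)(C)C(C)(C)C)CC(C)=O
F3 | step 5 | ethyl (6R)-7-{[tert-butyl(dimethyl)silyl]oxy}-4,6-dihydroxy-4,6-dimethylhept-2-ynoate (both C-4 epimers) | CCOC(=O)C#CC(C)(O)C[C@@](C)(O)CO[Si](C)(C)C(C)(C)C
F4 | step 5 | 5-[(2R)-3-{[tert-butyl(dimethyl)silyl]oxy}-2-hydroxy-2-methylpropyl]-5-methylfuran-2(5H)-one (both C-5 epimers) | CC1(C[C@@](C)(O)CO[Si](C)(C)C(C)(C)C)OC(=O)C=C1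
F5 | step 5 | (3aS,5R,6aS)-5-({[tert-butyl(dimethyl)silyl]oxy}methyl)-5,6a-dimethyltetrahydrofuro[3,2-b]furan-2(3H)-one | C[C@]1(CO[Si](C)(C)C(C)(C)C)C[C@]2(C)OC(=O)C[C@@H]2O1
F6 | step 5 | (3aR,5R,6aR)-5-({[tert-butyl(dimethyl)silyl]oxy}methyl)-5,6a-dimethyltetrahydrofuro[3,2-b]furan-2(3H)-one | C[C@]1(CO[Si](C)(C)C(C)(C)C)C[C@@]2(C)OC(=O)C[C@H]2O1
F7 | step 5 | (3aS,5R,6aS)-5-(hydroxymethyl)-5,6a-dimethyltetrahydrofuro[3,2-b]furan-2(3H)-one | C[C@]1(CO)C[C@]2(C)OC(=O)C[C@@H]2O1
F8 | step 5 | (3aS,5R,6aS)-5,6a-dimethyl-2-oxohexahydrofuro[3,2-b]furan-5-carbaldehyde | C[C@]1(C=O)C[C@]2(C)OC(=O)C[C@@H]2O1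
F9 | step 3 | (2R)-2-hydroxy-2-methylpent-4-en-1-yl 3,3-dimethoxypropanoate | C[C@](O)(COC(=O)CC(OC)OC)CC=C
F10 | step 11 | 2-[(2R,3S,5R)-5-{(1Z)-12-[4-(benzyloxy)phenyl]dodec-1-en-1-yl}-3-hydroxy-3,5-dimethyloxolan-2-yl]acetaldehyde | C[C@]1(/C=C\CCCCCCCCCCc2ccc(OCc3ccccc3)cc2)C[C@](C)(O)[C@@H](CC=O)O1
F11 | step 11 | (3aS,5R,6aS)-5-{(1Z)-12-[4-(benzyloxy)phenyl]dodec-1-en-1-yl}-5,6a-dimethylhexahydrofuro[3,2-b]furan-2-ol (both anomers) | C[C@]1(/C=C\CCCCCCCCCCc2ccc(OCc3ccccc3)cc2)C[C@]2(C)OC(O)C[C@@H]2O1
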